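Remark: the target has no stereocentre and is achiral. Ring A is written throughout in the dienol tautomer of the given SMILES, and all keto–enol tautomers are treated as one compound.

## The problem

The target has two six-membered rings joined by one CH2 group. Ring B is an aromatic acetylphloroglucinol monomethyl ether; ring A is a dearomatised gem-dimethyl β-triketone (acetylfilicinic acid). There is no stereocentre, so the difficulty is purely constitutional.

Both bridge termini are strong, nearly equal carbon nucleophiles. Any free one-carbon electrophile therefore gives the two symmetrical dimers beside the mixed one, and the usual ring B precursor has two equivalent free ring carbons, so over-bridging follows. Only one of the three ring B oxygens is methylated (para to the acetyl group, ortho to the bridge). In ring A two methyl groups must go on one carbon while the neighbouring carbon stays free for the bridge.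

The finished bridge is labile. Phenoxide-driven retro-Michael cleavage scrambles it in alkali, acid closes pyran rings across it, and hot alkali removes the acetyl groups.

The feature that opens a different route is the polyketide pattern of ring B. Read as an acetate chain, its carbons are:

- C1: the C–OH carbon next to the bridge carbon
- C2: the bridge-bearing carbon
- C3: the C–OMe carbon
- C4: the C–H carbon
- C5: the second C–OH carbon
- C6: the acetyl-bearing carbon, with the acetyl group as C7–C8

C1–C6 with the methyl ether on C3 is exactly 4-methoxy-6-methyl-2-pyranone carrying the bridge on pyranone C3. Because C2 bears the bridge, the only folding of this chain that can end in an arene is the Claisen closure C6→C1.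

## Retrosynthesis

**12 ⇒ 11 ⇒ 10 ⇒ 9.** Ring B is not brought in as an arene; it is unfolded.

- Bonds cut: the ring B bond between the acetyl-bearing carbon and the C–OH carbon next to the bridge (chain C6–C1) gives the open-chain ester 11. Relactonisation to the acetonylpyranone 10 and removal of the acetyl unit (C6–C7) lead to the bridged pyranone 9.
- Against the neighbours: cutting the other C(acetyl)–C(OH) bond would put the bridge on pyranone C5, which has no simple chemistry. Cutting the bridge itself is the classical plan and brings back the cross-coupling problem.
- Gain: 9 lacks ring B altogether, is two carbons smaller, and already holds the methyl ether and the single bridge in the right places.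
- Asked of the forward reaction: acetylation of the pyranone methyl group in the presence of the acidic ring A, lactone opening, and a C6→C1 Claisen closure in preference to any aldol mode, all under conditions that do not scramble the bridge.

**9 ⇒ 3 + 7 (through 8).** The bond between the bridge carbon and ring A is cut, first as a C=C bond (alkylidene trione 8), then as a Knoevenagel disconnection.

- The bridge carbon is thus delivered as the formyl carbon of pyranone aldehyde 7, bound to one partner before the two meet. No symmetrical dimer can form, and 7 has no enolisable hydrogen.
- Cutting the other bridge bond (CH2–pyranone C3) would need a C-nucleophilic 4-methoxypyranone, which it is not.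
- Asked of the forward reaction: condensation at the one ring C–H of acetylfilicinic acid 3 and hydride transfer to 8 faster than a second addition of 3.

**7 ⇒ 6 ⇒ 4 (through 5).** The C4–OMe bond is cut to the vinylogous acid chloride 6. The C3–CHO and C4–Cl bonds are then cut together (through iminium salt 5) back to triacetic acid lactone 4.

- C3 of 4 is its only strongly nucleophilic carbon, and a single chloroformylation puts in both the bridge carbon and a leaving group at C4.
- Methylating first and formylating afterwards is the weaker order, because a 4-methoxypyranone is a poor nucleophile at C3.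

**3 ⇒ 1 (through 2).** The two C–CH3 bonds at the quaternary carbon of ring A are cut, leading through the monomethyl compound 2 to phloroacetophenone 1.

- This dearomative double C-methylation is the shortest access to the gem-dimethyl triketone.
- It leaves exactly one ring C–H, the one the bridge needs.

## Roads not taken

**Alternative 1:** (the obvious one) Cut both bridge bonds and join the two preformed rings, 3 and purchased 1-(2,6-dihydroxy-4-methoxyphenyl)ethanone A1, with CH2O or a Mannich base of one partner.

- It is shorter (two steps), but it has no structural control.
- Both partners are strong C-nucleophiles, so the mixed product comes with the symmetrical dimers A2 (from 3) and A3 (from A1).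
- A1 has two equivalent free ring carbons, so chains grow beyond the dimer.
- All these species interconvert by retro-Michael cleavage under the coupling conditions and are hard to separate.
- A variant pre-attaches the bridge carbon as aldehyde A4 and reduces the condensation product. This cures the cross-selectivity, but the formyl carbon of A4 lies between free hydroxyl groups, so the condensation product is an ortho-quinone-methide-like species open to chromene closure.
- The chosen plan spends three more steps to make each bridge bond once, at a site with no such hydroxyl group, and to have ring B arise with exactly one bridge.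

**Alternative 2:** Cut the two C–CH3 bonds of ring A last and dearomatise the diarylmethane A5 with MeI and base.

- A5 has a second free ring carbon on ring B, flanked by OMe and OH, that is about as nucleophilic as the one on ring A. Nuclear methylation of ring B and O-methylation would compete.
- Making A5 still requires the unsymmetrical bridging of two phloroglucinols (1 and A1), one of which has two free carbons.
- The chosen plan does the methylation on 1, where the outcome is known and nothing else is at risk.

**Alternative 3:** Fold ring A instead of ring B, by Claisen closure (C6→C1) of the gem-dimethyl triketo ester A6 hung on the benzylic carbon of a finished ring B.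

- Ring A is available in one step from 1, so building it from a chain gains nothing.
- A6 has three enolisable ketones and free phenols, which would need protection during chain assembly.
- A competing aldol closure (C8→C3) to a resorcinol is not blocked.
- The bridge to ring B would still have to be made selectively beforehand.
- For ring B, by contrast, the masked chain exists ready-made as a pyranone, with the methyl ether and the double-bond geometry fixed.

Key step: step 5

## Route

Step 1
Reactants: 1 1-(2,4,6-trihydroxyphenyl)ethanone (phloroacetophenone)
Product: 3 2-acetyl-3,5-dihydroxy-4,4-dimethylcyclohexa-2,5-dien-1-one (acetylfilicinic acid), via C-monomethyl phloroacetophenone 2 (not isolated)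
Conditions: NaOMe (3 equiv), MeI (2.2 equiv), MeOH, 0 → 25 °C; then 1 M HCl
Reagents that add atoms: iodomethane, CI
Why: Dearomative C-alkylation of a phloroglucinol anion: the ambident phenoxide of 1 reacts with the soft electrophile at ring carbon in the protic solvent, and the anion of 2 should be methylated again at the same carbon to give the cross-conjugated gem-dimethyl triketone 3; the isomeric and over-methylated by-products are expected and are to be removed by crystallisation; no stereocentre is formed.

Step 2
Reactants: 4 4-hydroxy-6-methyl-2H-pyran-2-one (triacetic acid lactone)
Product: 6 4-chloro-6-methyl-2-oxo-2H-pyran-3-carbaldehyde, via iminium chloride 5 (not isolated)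
Conditions: POCl3 (2.5 equiv), DMF, 0 → 60 °C; then ice water
Reagents that add atoms: N,N-dimethylformamide, CN(C)C=O; phosphoryl chloride, O=P(Cl)(Cl)Cl; water, O (aldehyde oxygen, on hydrolysis of 5)
Why: Vilsmeier–Haack–Arnold chloroformylation of a cyclic 1,3-dicarbonyl enol, standard for 4-hydroxycoumarins and 4-hydroxy-2-pyranones: the chloroiminium salt attacks C3, the most nucleophilic carbon of 4, and turns the 4-hydroxyl group into a vinylogous acid chloride; aqueous work-up hydrolyses 5 to the aldehyde.

Step 3
Reactants: 6 4-chloro-6-methyl-2-oxo-2H-pyran-3-carbaldehyde
Product: 7 4-methoxy-6-methyl-2-oxo-2H-pyran-3-carbaldehyde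
Conditions: NaOMe (1.0 equiv), MeOH–THF, −20 → 0 °C
Reagents that add atoms: sodium methoxide, C[O-].[Na+]
Why: Nucleophilic vinylic substitution (addition–elimination) at C4, which is β to both the lactone carbonyl and the formyl group and carries chloride as leaving group; with one equivalent of methoxide at low temperature this should outrun attack at the lactone carbonyl.

Step 4
Reactants: 3 acetylfilicinic acid; 7 4-methoxy-6-methyl-2-oxo-2H-pyran-3-carbaldehyde
Product: 9 3-[(5-acetyl-2,4-dihydroxy-3,3-dimethyl-6-oxocyclohexa-1,4-dien-1-yl)methyl]-4-methoxy-6-methyl-2H-pyran-2-one, via alkylidene trione 8 (not isolated)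
Conditions: Hantzsch ester (diethyl 2,6-dimethyl-1,4-dihydropyridine-3,5-dicarboxylate, 1.1 equiv), L-proline (10 mol %), CH2Cl2, 25 °C
Reagents that add atoms: none
Why: Three-component reductive alkylation of a cyclic 1,3-dicarbonyl compound: Knoevenagel condensation of the single ring C–H of 3 with the non-enolisable aldehyde 7 gives the alkylidene trione 8, a strong hydride acceptor that the Hantzsch ester should reduce by conjugate transfer hydrogenation before a second molecule of 3 adds. The bridge carbon arrives bound to one partner, so no symmetrical dimer can form, and the formyl carbon of 7 lies between a lactone carbonyl and a methyl ether, so no hydroxyl group is at hand to close a pyran ring. No stereocentre is formed (8 is an E/Z mixture of no consequence).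

Step 5
Reactants: 9 3-[(5-acetyl-2,4-dihydroxy-3,3-dimethyl-6-oxocyclohexa-1,4-dien-1-yl)methyl]-4-methoxy-6-methyl-2H-pyran-2-one
Product: 12 2-acetyl-6-[(3-acetyl-2,4-dihydroxy-6-methoxyphenyl)methyl]-3,5-dihydroxy-4,4-dimethylcyclohexa-2,5-dien-1-one (the target), via acetonylpyranone 10 (not isolated), via open-chain methyl ester 11 (not isolated)
Conditions: LiN(iPr)2 (3.3 equiv), THF–DMPU, −78 °C; MeC(O)N(OMe)Me (1.2 equiv), −78 → 0 °C; then MeOH, Mg(OMe)2 (4 equiv), 55 °C; 1 M HCl, 0 °C
Reagents that add atoms: N-methoxy-N-methylacetamide, CC(=O)N(C)OC (acetyl group of 10, 11 and 12); Mg(OMe)2, C[O-].C[O-].[Mg+2] (ester methoxy group of 11 only, lost again on ring closure)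
Why: Two equivalents of LiN(iPr)2 convert ring A into its dienolate dianion and the third removes a proton from the C6-methyl group of the pyranone, the only remaining acidic C–H because it is vinylogous to the lactone carbonyl; the Weinreb amide acetylates this carbanion without over-addition and methanol then releases 10. Mg(OMe)2 opens the lactone at C2 to ester 11, whose C2=C3 double bond keeps the ester carbon C1 and C4 on the same side as they were in the ring, and the magnesium-chelated C5/C7 diketonate acylates C6 with the ester (Claisen condensation of Dieckmann type, 6-exo-trig at the ester carbonyl with the enolate carbon inside the new ring), after which loss of methoxide and enolisation give aromatic ring B with OH, bridge, OMe, H, OH and acetyl on C1 to C6 in that order. The closest known reaction types are the acylation of lithiated 4-methoxy-6-methyl-2-pyranone at its methyl group and the Mg(OMe)2-induced conversion of 6-(2-oxoalkyl)-4-methoxy-2-pyranones, as masked 3,5,7-triketo esters, into 2-acyl-5-methoxyresorcinols. The step needs site selectivity in the deprotonation, which the dianionic state of ring A secures because its acetyl methyl group could only be deprotonated to a trianion within one ring, and it needs Claisen instead of aldol folding, which the substrate secures because C2 bears the bridge and would end as a quaternary, non-aromatisable carbon in the aldol mode while C3 is held as a methyl enol ether whose exchange with methoxide is degenerate. Reversible side equilibria (O-acylation of a ring A enolate by the ester, E/Z isomerisation of 11) should drain into the arene, which is taken out of the equilibrium as a magnesium chelate of its two o-acyl enol units; this chelation and the cold acidic work-up are also what should hold back retro-Michael scrambling of the bridge. No stereocentre is created.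

## Compound list

1 | 1-(2,4,6-trihydroxyphenyl)ethanone (phloroacetophenone) | CC(=O)c1c(O)cc(O)cc1O | starting material
2 | 1-(2,4,6-trihydroxy-3-methylphenyl)ethanone (formed in the flask, not isolated) | CC(=O)c1c(O)cc(O)c(C)c1O | intermediate
3 | 2-acetyl-3,5-dihydroxy-4,4-dimethylcyclohexa-2,5-dien-1-one (acetylfilicinic acid) | CC(=O)C1=C(O)C(C)(C)C(O)=CC1=O | intermediate
4 | 4-hydroxy-6-methyl-2H-pyran-2-one (triacetic acid lactone) | CC1=CC(O)=CC(=O)O1 | starting material
5 | [(4-chloro-6-methyl-2-oxo-2H-pyran-3-yl)methylidene]dimethylammonium chloride (formed in the flask, not isolated) | C[N+](C)=CC1=C(Cl)C=C(C)OC1=O.[Cl-] | intermediate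
6 | 4-chloro-6-methyl-2-oxo-2H-pyran-3-carbaldehyde | CC1=CC(Cl)=C(C=O)C(=O)O1 | intermediate
7 | 4-methoxy-6-methyl-2-oxo-2H-pyran-3-carbaldehyde | COC1=C(C=O)C(=O)OC(C)=C1 | intermediate
8 | 2-acetyl-3-hydroxy-6-[(4-methoxy-6-methyl-2-oxo-2H-pyran-3-yl)methylidene]-4,4-dimethylcyclohex-2-ene-1,5-dione (E/Z mixture, formed in the flask, not isolated) | CC(=O)C1=C(O)C(C)(C)C(=O)C(=CC2=C(OC)C=C(C)OC2=O)C1=O | intermediate
9 | 3-[(5-acetyl-2,4-dihydroxy-3,3-dimethyl-6-oxocyclohexa-1,4-dien-1-yl)methyl]-4-methoxy-6-methyl-2H-pyran-2-one | COC1=C(CC2=C(O)C(C)(C)C(O)=C(C(C)=O)C2=O)C(=O)OC(C)=C1 | intermediate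
10 | 3-[(5-acetyl-2,4-dihydroxy-3,3-dimethyl-6-oxocyclohexa-1,4-dien-1-yl)methyl]-4-methoxy-6-(2-oxopropyl)-2H-pyran-2-one (formed in the flask, not isolated) | COC1=C(CC2=C(O)C(C)(C)C(O)=C(C(C)=O)C2=O)C(=O)OC(CC(C)=O)=C1 | intermediate
11 | methyl (2E)-2-[(5-acetyl-2,4-dihydroxy-3,3-dimethyl-6-oxocyclohexa-1,4-dien-1-yl)methyl]-3-methoxy-5,7-dioxooct-2-enoate (ester carbon and C4 on the same side; formed in the flask, not isolated) | COC(=O)/C(CC1=C(O)C(C)(C)C(O)=C(C(C)=O)C1=O)=C(/OC)CC(=O)CC(C)=O | intermediate
12 | 2-acetyl-6-[(3-acetyl-2,4-dihydroxy-6-methoxyphenyl)methyl]-3,5-dihydroxy-4,4-dimethylcyclohexa-2,5-dien-1-one | COc1cc(O)c(C(C)=O)c(O)c1CC1=C(O)C(C)(C)C(O)=C(C(C)=O)C1=O | target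

## Step count and least certain steps

Total step count: 5 (the one-pot key step counted as one). Longest linear sequence: 4 steps (4 → 6 → 7 → 9 → 12); the one-step branch 1 → 3 joins at step 4.

**Step 5 (key step).**

- What may go wrong: the dilithium salt of ring A may be poorly soluble, so formation and acetylation of the pyranone carbanion stay incomplete. In the methoxide stage, retro-Michael cleavage and recombination may scramble the bridge of the product, and retro-Claisen loss of an acetyl group may occur.
- Fallback: ring B is made before the bridge, so that no folding is needed. It sets out from 3 and returns to the route at 12. Purchased 1-(2,6-dihydroxy-4-methoxyphenyl)ethanone F1 would be mono-formylated under Vilsmeier–Haack conditions (POCl3, DMF, EtOAc) to 3-acetyl-2,4-dihydroxy-6-methoxybenzaldehyde F2. F2 would then be joined to 3 by the Knoevenagel/Hantzsch ester reductive alkylation of step 4 to give 12 directly. The bridge carbon still arrives bound to one partner.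

**Step 4.**

- What may go wrong: nucleophiles (the enol of 3 or the amine catalyst) may add at C4 of 7 with loss of methoxide instead of condensing at the formyl carbon. A second molecule of 3 may add to 8 faster than hydride is transferred. The acidic medium may close a pyran ring across the new bridge with loss of methanol.
- Fallback: the bridge bond is made by cation alkylation instead of condensation/reduction. It sets out from 7 and returns at 9. Luche reduction (NaBH4, CeCl3·7H2O, MeOH, −40 °C) would give 3-(hydroxymethyl)-4-methoxy-6-methyl-2H-pyran-2-one F3. Acid-catalysed dehydrative C-alkylation of 3 with F3 (TsOH·H2O, 10 mol %, MeCN, 0 → 20 °C) through the methoxy-stabilised allylic cation should then give 9.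

**Step 3.**

- What may go wrong: methoxide may open the pyranone at the lactone carbonyl, add reversibly to the aldehyde and start hydride-transfer side reactions, or traces of water may return the 4-hydroxy aldehyde.
- Fallback: the methyl ether is put in first and the formyl group last. It sets out from 4 and returns at 7, bypassing 6. O-Methylation of 4 (Me2SO4, K2CO3, acetone, reflux) would give 4-methoxy-6-methyl-2H-pyran-2-one F4. Bromination at C3 (NBS, MeCN, 25 °C) would give 3-bromo-4-methoxy-6-methyl-2H-pyran-2-one F5. Palladium-catalysed reductive carbonylation (Pd(OAc)2, di(1-adamantyl)-n-butylphosphine, CO/H2, TMEDA, toluene, 100 °C) should then give 7.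

**Step 1.**

- What may go wrong: methylation may run on to the second free ring carbon, which is the carbon the bridge needs, or stop at 2; O-methylation may also intervene. The result would be a mixture that lowers the supply of 3.
- Fallback: the bridge is installed before the methyl groups, so that it occupies the carbon that must not be methylated. It sets out from 1 and returns at 9. Reductive alkylation of 1 (in excess) with 7 under the conditions of step 4 would give 3-[(3-acetyl-2,4,6-trihydroxyphenyl)methyl]-4-methoxy-6-methyl-2H-pyran-2-one F6. Double C-methylation of its one remaining ring carbon (MeI, NaOMe, MeOH, 0 → 25 °C) should then give 9.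

## Further compounds

F1 | step 5 | 1-(2,6-dihydroxy-4-methoxyphenyl)ethanone (purchased) | COc1cc(O)c(C(C)=O)c(O)c1
F2 | step 5 | 3-acetyl-2,4-dihydroxy-6-methoxybenzaldehyde | COc1cc(O)c(C(C)=O)c(O)c1C=O
F3 | step 4 | 3-(hydroxymethyl)-4-methoxy-6-methyl-2H-pyran-2-one | COC1=C(CO)C(=O)OC(C)=C1
F4 | step 3 | 4-methoxy-6-methyl-2H-pyran-2-one | COC1=CC(=O)OC(C)=C1
F5 | step 3 | 3-bromo-4-methoxy-6-methyl-2H-pyran-2-one | COC1=C(Br)C(=O)OC(C)=C1
F6 | step 1 | 3-[(3-acetyl-2,4,6-trihydroxyphenyl)methyl]-4-methoxy-6-methyl-2H-pyran-2-one | COC1=C(Cc2c(O)cc(O)c(C(C)=O)c2O)C(=O)OC(C)=C1
A1 | alternative 1 | 1-(2,6-dihydroxy-4-methoxyphenyl)ethanone | COc1cc(O)c(C(C)=O)c(O)c1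
A2 | alternative 1 | 2,2'-methylenebis(6-acetyl-3,5-dihydroxy-4,4-dimethylcyclohexa-2,5-dien-1-one) (albaspidin AA) | CC(=O)C1=C(O)C(C)(C)C(O)=C(CC2=C(O)C(C)(C)C(O)=C(C(C)=O)C2=O)C1=O
A3 | alternative 1 | 1,1'-[methylenebis(2,4-dihydroxy-6-methoxy-3,1-phenylene)]diethanone | COc1cc(O)c(C(C)=O)c(O)c1Cc1c(OC)cc(O)c(C(C)=O)c1O
A4 | alternative 1 | 3-acetyl-2,4-dihydroxy-6-methoxybenzaldehyde | COc1cc(O)c(C(C)=O)c(O)c1C=O
A5 | alternative 2 | 1-{3-[(3-acetyl-2,4-dihydroxy-6-methoxyphenyl)methyl]-2,4,6-trihydroxyphenyl}ethanone | COc1cc(O)c(C(C)=O)c(O)c1Cc1c(O)cc(O)c(C(C)=O)c1O
A6 | alternative 3 | methyl 4-[(3-acetyl-2,4-dihydroxy-6-methoxyphenyl)methyl]-2,2-dimethyl-3,5,7-trioxooctanoate | COC(=O)C(C)(C)C(=O)C(Cc1c(OC)cc(O)c(C(C)=O)c1O)C(=O)CC(C)=O
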